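One mM of G that has reached L has given two mM of Q to the solution, and one that has stopped at X has given one; keep that count for what follows.

| setting | ash | maple | flask |
|---|---|---|---|
| G | 13 mM | 20 mM | 13 mM |
| Q | 65 mM | 65 mM | 65.0 mM |
| D | 1.9 mM (held) | 1.9 mM (held) | 1.9 mM (held) |
| temperature | 60 °C | 66 °C | 60 °C |
| remark | the very flask that is asked about, followed so far | run made earlier |  |
| time |  |  | 4.0 d |

ash run (percent of the G charged)

| time / h | L / % |
|---|---|
| 3.00 | 14.1 |
| 8.00 | 39.6 |
| 15.0 | 52.0 |
| 25.0 | 55.3 |
| 40.0 | 56.3 |
| 50.0 | 54.4 |
| 60.0 | 56.2 |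

maple run (percent of the G charged)

| time / min | L / % |
|---|---|
| 10.0 | 0.1 |
| 15.0 | 0 |
| 20.0 | 1.8 |
| 30.0 | 0.6 |
| 50.0 | 0 |
| 80.0 | 3.3 |
| 120 | 8.2 |

(scatter of a reading: 1 percentage point)

- percent here means G units held: one Z counts as two
- what is said of L includes Z
- at the start none of J is dissolved
- additions bring no volume worth counting
- the numbers in the tables scatter with a standard deviation of 1 percentage point
- candidate steps: G + J -> Q + X; X + J <-> Q + L; D <-> J; G + L <-> Z
- in an amount of L, one Z counts as one L

* L, in percent of the G first charged, at 4.0 d
* what to do for the largest gain in L; "none" if nothing gains more than 2 percentage points (epsilon / theta / eta / alpha / none)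
* L present, in percent of the G first charged, after theta
* L present, in percent of the G first charged, after alpha

- epsilon: at 4.0 d take out 90% of the Q then present, then wait 30 h
- theta: at 4.0 d add G, 50.0% of the amount charged, then wait 30 h
- eta: change nothing and wait 30 h more
- alpha: at 4.0 d raise the temperature by 25 K, then wait 30 h

Begin with the curve, then ask what its end state is. In maple, L still reads 0% at 50.0 min and 8.2% at 120 min, so the start is slow. In ash, L reads 14.1% at 3.00 h, then gains a share of 0.0510 h⁻¹ of the charge up to 8.00 h. From there to 15.0 h the slope is 0.0177 h⁻¹, so the readings show a knee around 8.00 h. From 25.0 h on, the readings stay flat, and their mean is 55.5%. By interpolation, the curve crossed half of that level near 5.68 h.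

A flat level this far from full conversion I read as the equilibrium of X + J <-> Q + L (thermodynamic control), with the G charged counted as X or L and c(J) at 1.9 mM. Then you need one number, the plateau quotient, c(L)·c(Q)/c(X) at the level, which is the equilibrium constant times c(J). The count gives c(Q) = 85.2 mM, so the plateau quotient is 107 mM.

My reckoning for ash at 4.0 d is the level itself, 55.5%, and eta gains nothing on a flat line. Epsilon cuts c(Q) to 8.52 mM, and each further mM of L adds one of Q. Solving the quotient gives 89.2%. Theta, counted anew with 19.5 mM of G, gives 79.4% of the G first charged, less than epsilon. The wait of 30 h exceeds the time of the first flat reading in ash, 25.0 h, so I count on both new levels being reached. Maple shows no level, so for alpha I give no number, and of the options I can reckon I choose epsilon.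

The forecast says 55.6%, epsilon, 79% after theta and, where I give no number, 56% after alpha, writing: “I assume little shift, which is a guess”.

The flask gives 55.5%, and epsilon is best with a gain of 33 percentage points, against 24 points for theta and −22 points for alpha. L stands at 79.2% after theta and 33.7% after alpha.

    G + J → Q + X (k = 0.160 L mol⁻¹ s⁻¹, Ea = 50.0 kJ mol⁻¹)
    X + J ⇌ Q + L (K = 56.0, k = 0.0160 L mol⁻¹ s⁻¹, Ea = 48.0 kJ mol⁻¹, ΔH = −37.0 kJ mol⁻¹)
    D ⇌ J, rate k3*(csat - [J]) (kL = 0.00360 s⁻¹)
    G + L ⇌ Z, settled at all times (K = 210 L mol⁻¹, ΔH = −31.0 kJ mol⁻¹)
    (constants at 60 °C)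

With the reaction enthalpy above, the plateau quotient at the higher temperature of alpha is 41.9 mM. Put into the same count, it gives 33.7% for ash after alpha, beside the 33.7% of the result. For the neighbour charged with 26 mM of Q, the quotient from ash gives 68.9%, and that flask ends at 68.9%.

The data are simulated with made-up constants; the scatter is artificial.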